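**Retrosynthetic overview**

Numbering: ring B is the benzene ring of the chroman (O1, C2, C3, C4, C4a, C5 to C8, C8a); ring A is the resorcinol ring (C1' carries the propyl chain, oxygens on C2' and C4', C5' carries the 1,1-dimethylallyl group). Both benzene rings are bought; the dihydropyran ring is the only ring formed, and it is formed last.
Last operation: C4–C4a and O1–C2 are disconnected together, and with them the C5'–CMe2 bond of ring A. This leads back to an isomer of the target, a 1,3-diarylpropane with a 1,1-dimethylallyl ether on O1 and a prenyl ether on O4'.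
Enabling feature: O1 sits on C8a, whose ortho neighbours are C8 (bearing the hydroxyl) and the unsubstituted C4a, and whose para carbon C6 bears the propyl chain. An allyl group leaving O1 by a [3,3] shift can therefore end only on C4a; it arrives as a prenyl group, and the freed O1–H closes onto its CMe2 carbon. The ring A prenyl ether is made to rearrange in the same pot before acid is added, because it would not survive the acid.
The diarylpropane comes from a chalcone (Claisen–Schmidt condensation, conjugate reduction, removal of the ketone oxygen through an ortho-quinone methide, semihydrogenation of a propargyl ether). The C5 prenyl group comes from a Stille coupling at a C5 bromide, and the O1 ether from alkylation of the catechol hydroxyl para to the formyl group.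

Key step: step 9

Remark: the target has no stereocentre, so no stereocontrol is needed; the only alkene geometry that arises (E in the chalcone) is erased in step 6. Tributyl(3-methylbut-2-en-1-yl)stannane, 3-chloro-3-methylbut-1-yne and 1-bromo-3-methylbut-2-ene are taken as purchased reagents.

**Route**

Step 1
Reactants: 1 2-bromo-4,5-dimethoxybenzaldehyde
Product: 2 2-bromo-4,5-dihydroxybenzaldehyde
Conditions: BBr3 (3 equiv), CH2Cl2, -78 °C to 20 °C; H2O
Reagents that add atoms: none
Why: Lewis acid cleavage of both aryl methyl ethers with BBr3 is placed first, before any acid-sensitive alkene is present, and should leave the aryl bromide and the formyl group untouched.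

Step 2
Reactants: 2 2-bromo-4,5-dihydroxybenzaldehyde
Product: 3 4,5-dihydroxy-2-(3-methylbut-2-en-1-yl)benzaldehyde
Conditions: tributyl(3-methylbut-2-en-1-yl)stannane (1.5 equiv), Pd(PPh3)4 (5 mol %), DMF, 90 °C, degassed
Reagents that add atoms: tributyl(3-methylbut-2-en-1-yl)stannane, CCCC[Sn](CCCC)(CCCC)CC=C(C)C
Why: Stille coupling: zerovalent palladium inserts into the C–Br bond activated by the ortho formyl group, and reductive elimination at the unsubstituted allyl terminus should give the linear prenyl arene under neutral conditions that a free catechol tolerates.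

Step 3
Reactants: 3 4,5-dihydroxy-2-(3-methylbut-2-en-1-yl)benzaldehyde
Product: 4 5-hydroxy-4-[(2-methylbut-3-yn-2-yl)oxy]-2-(3-methylbut-2-en-1-yl)benzaldehyde
Conditions: 3-chloro-3-methylbut-1-yne (1.3 equiv), K2CO3 (1.1 equiv), KI, CuI (5 mol %), DMF, 40 °C
Reagents that add atoms: 3-chloro-3-methylbut-1-yne, C#CC(C)(C)Cl
Why: Copper-assisted Williamson-type propargylic etherification: with one equivalent of base the phenoxide forms at the hydroxyl para to the formyl group (the more acidic one), so the tertiary propargyl group should go onto the oxygen that becomes O1.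

Step 4
Reactants: 5 1-(2,4-dihydroxyphenyl)ethan-1-one
Product: 6 1-{2-hydroxy-4-[(3-methylbut-2-en-1-yl)oxy]phenyl}ethan-1-one
Conditions: 1-bromo-3-methylbut-2-ene (1.1 equiv), K2CO3, acetone, 56 °C
Reagents that add atoms: 1-bromo-3-methylbut-2-ene, CC(C)=CCBr
Why: Williamson ether synthesis: the hydroxyl ortho to the acetyl group is held in a hydrogen bond to the carbonyl oxygen, so only the para hydroxyl should be alkylated.

Step 5
Reactants: 4 5-hydroxy-4-[(2-methylbut-3-yn-2-yl)oxy]-2-(3-methylbut-2-en-1-yl)benzaldehyde; 6 1-{2-hydroxy-4-[(3-methylbut-2-en-1-yl)oxy]phenyl}ethan-1-one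
Product: 7 (E)-3-{5-hydroxy-4-[(2-methylbut-3-yn-2-yl)oxy]-2-(3-methylbut-2-en-1-yl)phenyl}-1-{2-hydroxy-4-[(3-methylbut-2-en-1-yl)oxy]phenyl}prop-2-en-1-one
Conditions: KOH, EtOH/H2O, 20 °C; AcOH
Reagents that add atoms: none
Why: Claisen–Schmidt condensation of the methyl ketone enolate with the non-enolizable aldehyde and loss of water should give the E enone; the ethers, the alkyne and the alkenes are inert to hydroxide.

Step 6
Reactants: 7 the chalcone of step 5
Product: 8 3-{5-hydroxy-4-[(2-methylbut-3-yn-2-yl)oxy]-2-(3-methylbut-2-en-1-yl)phenyl}-1-{2-hydroxy-4-[(3-methylbut-2-en-1-yl)oxy]phenyl}propan-1-one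
Conditions: Zn dust, NH4Cl, EtOH/H2O, 70 °C
Reagents that add atoms: none
Why: Dissolving-metal conjugate reduction: zinc transfers electrons only to the conjugated enone and NH4Cl supplies the protons, so the isolated trisubstituted alkenes, the terminal alkyne and the allyl and propargyl ethers should stay untouched.

Step 7
Reactants: 8 the dihydrochalcone of step 6
Product: 12 2-(3-{5-hydroxy-4-[(2-methylbut-3-yn-2-yl)oxy]-2-(3-methylbut-2-en-1-yl)phenyl}propyl)-5-[(3-methylbut-2-en-1-yl)oxy]phenol, via bis(ethyl carbonate) 9 (not isolated), via ortho-quinone methide 10 (not isolated), via ring B ethyl carbonate 11 (not isolated)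
Conditions: ClCO2Et (2.5 equiv), Et3N, THF, 0 °C; NaBH4, THF/H2O, 0 °C to 20 °C; 2 M NaOH, 20 °C; NH4Cl
Reagents that add atoms: none
Why: Deoxygenation of an ortho-hydroxyaryl ketone through its aryl carbonate: hydride reduces the ketone, the alkoxide takes over the ethoxycarbonyl group and is expelled as ethyl carbonate to give ortho-quinone methide 10, NaBH4 reduces this at the exocyclic carbon, and NaOH cleaves the remaining ring B carbonate in the same flask.

Step 8
Reactants: 12 the propargyl ether of step 7
Product: 13 2-(3-{5-hydroxy-4-[(2-methylbut-3-en-2-yl)oxy]-2-(3-methylbut-2-en-1-yl)phenyl}propyl)-5-[(3-methylbut-2-en-1-yl)oxy]phenol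
Conditions: H2 (1 atm), Pd/CaCO3 poisoned with Pb(OAc)2, quinoline, EtOAc, 20 °C, stopped after one equivalent of H2
Reagents that add atoms: none
Why: Lindlar-type semihydrogenation of the terminal alkyne on poisoned palladium should stop at the vinyl group and spare the trisubstituted alkenes; the product is kept below 30 °C and used at once, because it is the substrate of the thermal step.

Step 9
Reactants: 13 the bis-ether of step 8
Product: 16 kazinol D, via ring B ortho-prenylphenol 14 (not isolated), via open tetraol 15 (not isolated)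
Conditions: 1,2-dichlorobenzene (0.02 M, degassed, Ar), 120 °C, then 180 °C; cool to 20 °C, Amberlyst 15 (sulfonic acid resin), 20 °C
Reagents that add atoms: none
Why: Mechanism: at 120 °C the 1,1-dimethylallyl group on O1 undergoes an aromatic Claisen [3,3] shift to C4a (C4–C4a bond) and the dienone tautomerizes to ortho-prenylphenol 14; at 180 °C the prenyl ether on O4' undergoes the second Claisen shift to C5' and gives tetraol 15; the sulfonic acid resin then protonates the C4a prenyl alkene at its CH carbon and the O1 hydroxyl captures the tertiary cation (O1–C2 bond). The closest known reaction types are the Claisen rearrangement of aryl 1,1-dimethylallyl ethers to ortho-prenylphenols, the Claisen rearrangement of aryl prenyl ethers to ortho-(1,1-dimethylallyl)phenols, and the acid-catalysed cyclization of ortho-prenylphenols to 2,2-dimethylchromans. The dihydropyran ring closes in the 6-endo-trig mode by cationic hydroalkoxylation, and no stereocentre is formed. Site selectivity on ring B is secured by the substitution pattern: C8 and C6 are occupied, a shift to C8 is reversible and unproductive, and C4a is the only carbon where the dienone can tautomerize. Site selectivity on ring A (C5' over C3') must come from the greater crowding of C3' between two oxygens, while C1', para to O4', is blocked by the chain. Chemoselectivity in the acid stage rests on three facts: the C5 prenyl group has no ortho hydroxyl, the ring A 1,1-dimethylallyl group could give only a secondary cation, and the acid-labile prenyl ether is consumed before acid is added.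

**Compound list**

1 | 2-bromo-4,5-dimethoxybenzaldehyde | COc1cc(Br)c(C=O)cc1OC | starting material
2 | 2-bromo-4,5-dihydroxybenzaldehyde | O=Cc1cc(O)c(O)cc1Br | intermediate
3 | 4,5-dihydroxy-2-(3-methylbut-2-en-1-yl)benzaldehyde | O=Cc1cc(O)c(O)cc1CC=C(C)C | intermediate
4 | 5-hydroxy-4-[(2-methylbut-3-yn-2-yl)oxy]-2-(3-methylbut-2-en-1-yl)benzaldehyde | O=Cc1cc(O)c(OC(C)(C)C#C)cc1CC=C(C)C | intermediate
5 | 1-(2,4-dihydroxyphenyl)ethan-1-one | CC(=O)c1ccc(O)cc1O | starting material
6 | 1-{2-hydroxy-4-[(3-methylbut-2-en-1-yl)oxy]phenyl}ethan-1-one | CC(=O)c1ccc(OCC=C(C)C)cc1O | intermediate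
7 | (E)-3-{5-hydroxy-4-[(2-methylbut-3-yn-2-yl)oxy]-2-(3-methylbut-2-en-1-yl)phenyl}-1-{2-hydroxy-4-[(3-methylbut-2-en-1-yl)oxy]phenyl}prop-2-en-1-one | O=C(/C=C/c1cc(O)c(OC(C)(C)C#C)cc1CC=C(C)C)c1ccc(OCC=C(C)C)cc1O | intermediate
8 | 3-{5-hydroxy-4-[(2-methylbut-3-yn-2-yl)oxy]-2-(3-methylbut-2-en-1-yl)phenyl}-1-{2-hydroxy-4-[(3-methylbut-2-en-1-yl)oxy]phenyl}propan-1-one | O=C(CCc1cc(O)c(OC(C)(C)C#C)cc1CC=C(C)C)c1ccc(OCC=C(C)C)cc1O | intermediate
9 | bis(ethyl carbonate) of 8 (both phenolic oxygens carry CO2Et) | CCOC(=O)Oc1cc(OCC=C(C)C)ccc1C(=O)CCc1cc(OC(=O)OCC)c(OC(C)(C)C#C)cc1CC=C(C)C | intermediate (not isolated)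
10 | ring A ortho-quinone methide: 6-alkylidene-3-(prenyloxy)cyclohexa-2,4-dien-1-one, the exocyclic carbon carrying the CH2CH2 link to ring B (ring B hydroxyl still as ethyl carbonate) | O=C1C=C(OCC=C(C)C)C=CC1=CCCc1cc(OC(=O)OCC)c(OC(C)(C)C#C)cc1CC=C(C)C | intermediate (not isolated)
11 | ethyl carbonate of 12 at the ring B hydroxyl | CCOC(=O)Oc1cc(CCCc2ccc(OCC=C(C)C)cc2O)c(CC=C(C)C)cc1OC(C)(C)C#C | intermediate (not isolated)
12 | 2-(3-{5-hydroxy-4-[(2-methylbut-3-yn-2-yl)oxy]-2-(3-methylbut-2-en-1-yl)phenyl}propyl)-5-[(3-methylbut-2-en-1-yl)oxy]phenol | Oc1cc(OCC=C(C)C)ccc1CCCc1cc(O)c(OC(C)(C)C#C)cc1CC=C(C)C | intermediate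
13 | 2-(3-{5-hydroxy-4-[(2-methylbut-3-en-2-yl)oxy]-2-(3-methylbut-2-en-1-yl)phenyl}propyl)-5-[(3-methylbut-2-en-1-yl)oxy]phenol | Oc1cc(OCC=C(C)C)ccc1CCCc1cc(O)c(OC(C)(C)C=C)cc1CC=C(C)C | intermediate
14 | 5-(3-{2-hydroxy-4-[(3-methylbut-2-en-1-yl)oxy]phenyl}propyl)-3,4-bis(3-methylbut-2-en-1-yl)benzene-1,2-diol | Oc1cc(OCC=C(C)C)ccc1CCCc1cc(O)c(O)c(CC=C(C)C)c1CC=C(C)C | intermediate (not isolated)
15 | 5-{3-[2,4-dihydroxy-5-(2-methylbut-3-en-2-yl)phenyl]propyl}-3,4-bis(3-methylbut-2-en-1-yl)benzene-1,2-diol | C=CC(C)(C)c1cc(CCCc2cc(O)c(O)c(CC=C(C)C)c2CC=C(C)C)c(O)cc1O | intermediate (not isolated)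
16 | kazinol D, 4-{3-[8-hydroxy-2,2-dimethyl-5-(3-methylbut-2-en-1-yl)-3,4-dihydro-2H-chromen-6-yl]propyl}-6-(2-methylbut-3-en-2-yl)benzene-1,3-diol | C=CC(C)(C)c1cc(CCCc2cc(O)c3c(c2CC=C(C)C)CCC(C)(C)O3)c(O)cc1O | target

**Step count and risks**

Total step count: 9. Longest linear sequence: 8 steps (steps 1, 2, 3, 5, 6, 7, 8, 9); step 4 is the one-step branch for ring A.

The three steps most likely to fail:

1. Step 9. What may go wrong: during the 180 °C stage the ring A phenol that has just formed can add to its own 1,1-dimethylallyl group or lose the C5 unit; the ring A shift can go partly to C3'; and the acid stage can begin to touch the other alkenes. Fallback (sets out from 13, comes back at 16): the sigmatropic shifts are run with trapping of every phenol, and the ring closure becomes a step of its own. Heating 13 in Ac2O/N,N-diethylaniline with NaOAc (120 °C, then 185 °C) should give the tetraacetate F1, in which no free phenol is left next to an alkene. K2CO3 in degassed MeOH at 20 °C should release the open tetraol 15, which is now isolated. Amberlyst 15 in CH2Cl2 at 0 °C should then close the dihydropyran ring to 16 under conditions that can be followed and stopped.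

2. Step 6. What may go wrong: reductive dimerization of the enone at its β-carbon, ring closure of the ortho-hydroxy enone to a flavanone, or incomplete conversion. Fallback (sets out from 7, comes back at 13): the order of the reductions is changed so that the conjugate reduction meets no alkyne and can be done by hydride transfer at 20 °C. Semihydrogenation of 7 over Pd/CaCO3 poisoned with Pb(OAc)2 (H2, quinoline, EtOAc, 20 °C) should give the 1,1-dimethylallyl ether chalcone F2. Copper hydride made in the flask from Cu(OAc)2·H2O, PPh3 and polymethylhydrosiloxane (toluene/t-BuOH, 20 °C, fluoride work-up) should reduce only the enone alkene and give the dihydrochalcone F3. The deoxygenation of step 7 (ClCO2Et, Et3N; NaBH4; NaOH; all at 0 to 20 °C) should then lead through the bis(ethyl carbonate) F4, the ortho-quinone methide F5 and the ring B ethyl carbonate F6 to 13, which is taken into step 9 at once.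

3. Step 2. What may go wrong: protonolysis of the allylstannane by the acidic catechol hydroxyls, sequestration of the catalyst by the catechol, or partial transfer of the allyl group through its tertiary terminus. Fallback (sets out from 2, comes back at 3): the acidic hydroxyls are masked for the coupling. Ac2O/pyridine should give the diacetate F7, whose more electron-poor C–Br bond should couple with the same stannane (Pd(PPh3)4, toluene, 100 °C) to the prenylated diacetate F8. K2CO3/MeOH at 0 °C should then return catechol 3.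

Further compounds
F1 | step 9 | tetraacetate of 15 (all four phenolic oxygens acetylated) | C=CC(C)(C)c1cc(CCCc2cc(OC(C)=O)c(OC(C)=O)c(CC=C(C)C)c2CC=C(C)C)c(OC(C)=O)cc1OC(C)=O
F2 | step 6 | (E)-3-{5-hydroxy-4-[(2-methylbut-3-en-2-yl)oxy]-2-(3-methylbut-2-en-1-yl)phenyl}-1-{2-hydroxy-4-[(3-methylbut-2-en-1-yl)oxy]phenyl}prop-2-en-1-one | O=C(/C=C/c1cc(O)c(OC(C)(C)C=C)cc1CC=C(C)C)c1ccc(OCC=C(C)C)cc1O
F3 | step 6 | 3-{5-hydroxy-4-[(2-methylbut-3-en-2-yl)oxy]-2-(3-methylbut-2-en-1-yl)phenyl}-1-{2-hydroxy-4-[(3-methylbut-2-en-1-yl)oxy]phenyl}propan-1-one | O=C(CCc1cc(O)c(OC(C)(C)C=C)cc1CC=C(C)C)c1ccc(OCC=C(C)C)cc1O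
F4 | step 6 | bis(ethyl carbonate) of F3 | CCOC(=O)Oc1cc(OCC=C(C)C)ccc1C(=O)CCc1cc(OC(=O)OCC)c(OC(C)(C)C=C)cc1CC=C(C)C
F5 | step 6 | ring A ortho-quinone methide from F4 (ring B hydroxyl as ethyl carbonate) | O=C1C=C(OCC=C(C)C)C=CC1=CCCc1cc(OC(=O)OCC)c(OC(C)(C)C=C)cc1CC=C(C)C
F6 | step 6 | ethyl carbonate of 13 at the ring B hydroxyl | CCOC(=O)Oc1cc(CCCc2ccc(OCC=C(C)C)cc2O)c(CC=C(C)C)cc1OC(C)(C)C=C
F7 | step 2 | 4-bromo-5-formyl-1,2-phenylene diacetate | CC(=O)Oc1cc(Br)c(C=O)cc1OC(C)=O
F8 | step 2 | 4-formyl-5-(3-methylbut-2-en-1-yl)-1,2-phenylene diacetate | CC(=O)Oc1cc(CC=C(C)C)c(C=O)cc1OC(C)=O
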